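**Assumption:** the pinane unit of the target belongs to the (+)-pinene series, so (1R,5R)-(+)-α-pinene (≥97% ee grade) is the chiral source; enolisable triones are drawn as one enol tautomer.

## Retrosynthetic overview

1. Target 18 ⇒ O-methylation (C–O) of spiro-triketone 17 ⇒ radical hydroalkylative 5-exo spirocyclisation (new) of open-chain trione 16.
2. 16 ⇒ reductive opening of the allylic enol ether in oxa-Diels–Alder adduct 15 ⇒ C–O/C–C cycloaddition of pinenyl-trione 12 (through its oxadiene tautomer 14) with 4-methylpenta-1,3-diene 13.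
3. 12 ⇒ Knoevenagel-type union of trimethyl-trione 5 (from 2',4',6'-trihydroxyacetophenone 1) with (−)-nopinone 10 (from (+)-α-pinene 6).
4. Ring order: ring A by dearomatisation; pinane from the chiral pool; a transient dihydropyran; the cyclopentane last.

## Route

Step 1
Reactants: 1 2',4',6'-trihydroxyacetophenone
Product: 4 2-acetyl-4,6,6-trimethylcyclohexane-1,3,5-trione, via 3'-methyl-2',4',6'-trihydroxyacetophenone 2 (not isolated), via 3',5'-dimethyl-2',4',6'-trihydroxyacetophenone 3 (not isolated)
Conditions: NaOMe (4 equiv), MeI (3.1 equiv), MeOH, 0 to 25 °C; then aq. HCl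
Reagents that add atoms: iodomethane CI
Why: Alkylative dearomatisation of the acylphloroglucinol anion (syncarpic-acid-type C-methylation; the acetyl group blocks one ring carbon) runs through 2 and 3 and, with three equivalents of MeI, stops mainly at the gem-dimethyl trione; no stereocentre is formed.

Step 2
Reactants: 4 2-acetyl-4,6,6-trimethylcyclohexane-1,3,5-trione
Product: 5 2,2,4-trimethylcyclohexane-1,3,5-trione
Conditions: 6 M aq. HCl, 100 °C
Reagents that add atoms: none
Why: Acid-mediated retro-Claisen deacylation (the syncarpic acid procedure) removes the exocyclic acetyl group and frees the ring CH2 between two carbonyls.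

Step 3
Reactants: 6 (1R,5R)-(+)-α-pinene
Product: 9 (1R,5R)-(+)-β-pinene, via pinenylpotassium 7 (not isolated), via dimethyl myrtenylboronate 8 (not isolated)
Conditions: n-BuLi, KOtBu, hexane, 25 °C; B(OMe)3, −78 to 25 °C; then H2O
Reagents that add atoms: none
Why: Schlosser-base allylic metalation at C10, borylation and SE2' protodeboronation give the contrathermodynamic exocyclic alkene (Brown isomerisation) without touching the bridgehead stereocentres.

Step 4
Reactants: 9 (1R,5R)-(+)-β-pinene
Product: 10 (1S,5R)-(−)-nopinone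
Conditions: RuCl3·3H2O (2 mol%), NaIO4 (2.2 equiv), EtOAc/MeCN/H2O, 0 to 25 °C
Reagents that add atoms: sodium periodate [Na+].[O-]I(=O)(=O)=O
Why: RuO4-type oxidative cleavage (Sharpless conditions) of the 1,1-disubstituted alkene gives the ketone and leaves the bridgeheads unchanged.

Step 5
Reactants: 5 2,2,4-trimethylcyclohexane-1,3,5-trione; 10 (1S,5R)-(−)-nopinone
Product: 12 2-[(1S,5R)-6,6-dimethylbicyclo[3.1.1]hept-2-en-2-yl]-4,6,6-trimethylcyclohexane-1,3,5-trione, via aldol adduct 11 (not isolated)
Conditions: TiCl4 (2 equiv), pyridine (4 equiv), THF, 0 to 25 °C; aqueous work-up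
Reagents that add atoms: none
Why: In this TiCl4/pyridine (Lehnert) Knoevenagel-type condensation the titanium enolate of 5, which has a single CH2, adds to the nopinone carbonyl from the face anti to the gem-dimethyl bridge to give aldol adduct 11 as its titanium alkoxide, and loss of water with removal of a proton from pinane C3 ends at the conjugated dienol 12, whose new double bond lies in the pinene ring, so the carbinol centre is not carried on.

Step 6
Reactants: 12 2-[(1S,5R)-6,6-dimethylbicyclo[3.1.1]hept-2-en-2-yl]-4,6,6-trimethylcyclohexane-1,3,5-trione; 13 4-methylpenta-1,3-diene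
Product: 16 2-[(1S,2S,5R)-6,6-dimethyl-2-(4-methylpent-3-en-1-yl)bicyclo[3.1.1]heptan-2-yl]-4,6,6-trimethylcyclohexane-1,3,5-trione, via alkylidene trione 14 (not isolated), via spiro-dihydropyran cycloadduct 15 (not isolated)
Conditions: 13 (5 equiv), BHT (cat.), toluene, 110 °C (sealed tube); concentrate; then Pd(PPh3)4 (5 mol%), PhSiH3 (3 equiv), CH2Cl2, 25 °C
Reagents that add atoms: none
Why: On heating, 12 tautomerises by a 1,5-hydrogen shift from the enol oxygen to pinene C3 to the 1-oxadiene 14, which undergoes an inverse-electron-demand oxa-Diels–Alder reaction (Tietze type) with the terminal vinyl group of 13, forming the C–O bond and the C2–CH2 bond on the pinane face anti to the gem-dimethyl bridge (this sets pinane C2 with the ring A carbon syn to the bridge); all cycloadducts 15, whichever ring carbonyl and acetal configuration they carry, are then opened by Tsuji–Trost ionisation of the allylic enol ether and hydride transfer from PhSiH3 to the less hindered allyl terminus.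

Step 7
Reactants: 16 2-[(1S,2S,5R)-6,6-dimethyl-2-(4-methylpent-3-en-1-yl)bicyclo[3.1.1]heptan-2-yl]-4,6,6-trimethylcyclohexane-1,3,5-trione
Product: 17 O-demethyl target (spiro-triketone, enol form)
Conditions: 9-mesityl-10-methylacridinium tetrafluoroborate (5 mol%), methyl thiosalicylate (20 mol%), 2,6-lutidine (20 mol%), degassed 1,2-dichloroethane, 450 nm LEDs, 25 °C
Reagents that add atoms: none
Why: Proposed new method: a redox-neutral radical hydroalkylation (radical Conia-ene) in which the excited acridinium oxidises the lutidine-buffered enol of the 2-substituted 1,3-dione (or the trisubstituted alkene to its radical cation, which leads to the same bond), the electrophilic dicarbonyl radical closes 5-exo-trig onto the CH end of the alkene, and the tertiary radical is quenched by hydrogen-atom transfer from the thiol, which the reduced acridine and a proton regenerate; the isopropyl-bearing centre follows from a Beckwith–Houk chair with the CMe2 terminus pseudo-equatorial and anti to the bulkier bridgehead branch of the pinane, and the spiro centre from placing that terminus beside the flat C(=O)–C(Me)=C(OH) arm of ring A and away from the C(=O)–CMe2 arm; the closest known reaction types are the Mn(OAc)3-mediated oxidative cyclisation of unsaturated 1,3-dicarbonyls and acridinium/thiol anti-Markovnikov alkene hydrofunctionalisation.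

Step 8
Reactants: 17 O-demethyl target (spiro-triketone, enol form)
Product: 18 target CNP0307059.1
Conditions: TMSCHN2 (1.5 equiv), toluene/MeOH 4:1, 0 to 25 °C
Reagents that add atoms: trimethylsilyldiazomethane C[Si](C)(C)C=[N+]=[N-]
Why: O-Methylation of the only remaining enol (a vinylogous acid) with TMSCHN2 occurs at the oxygen flanked by CMe2 and not at the oxygen buried beside the spiro carbon, forming the C–O bond of the tasmanone-type methyl enol ether without changing any stereocentre.

## Compound list

1 | 2',4',6'-trihydroxyacetophenone | CC(=O)c1c(O)cc(O)cc1O | starting material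
2 | 3'-methyl-2',4',6'-trihydroxyacetophenone | CC(=O)c1c(O)cc(O)c(C)c1O | intermediate (not isolated)
3 | 3',5'-dimethyl-2',4',6'-trihydroxyacetophenone | CC(=O)c1c(O)c(C)c(O)c(C)c1O | intermediate (not isolated)
4 | 2-acetyl-4,6,6-trimethylcyclohexane-1,3,5-trione (dienol tautomer) | CC(=O)C1=C(O)C(C)=C(O)C(C)(C)C1=O | intermediate
5 | 2,2,4-trimethylcyclohexane-1,3,5-trione (dienol tautomer) | O=C1C=C(O)C(C)=C(O)C1(C)C | intermediate
6 | (1R,5R)-(+)-α-pinene | CC1=CC[C@@H]2C[C@H]1C2(C)C | starting material
7 | pinenylpotassium (α-pinene metalated at C10) | [K+].[CH2-]C1=CC[C@@H]2C[C@H]1C2(C)C | intermediate (not isolated)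
8 | dimethyl myrtenylboronate (boron on C10, pinane as in 6) | COB(OC)CC1=CC[C@@H]2C[C@H]1C2(C)C | intermediate (not isolated)
9 | (1R,5R)-(+)-β-pinene | C=C1CC[C@@H]2C[C@H]1C2(C)C | intermediate
10 | (1S,5R)-(−)-nopinone | O=C1CC[C@@H]2C[C@H]1C2(C)C | intermediate
11 | aldol adduct: 2-[(1S,2S,5R)-2-hydroxy-6,6-dimethylbicyclo[3.1.1]heptan-2-yl]-4,6,6-trimethylcyclohexane-1,3,5-trione (dienol tautomer; ring A anti and OH syn to the gem-dimethyl bridge; present in the flask as its titanium alkoxide) | CC1=C(O)C(C)(C)C(O)=C(C1=O)[C@]2(O)CC[C@@H]3C[C@H]2C3(C)C | intermediate (not isolated)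
12 | 2-[(1S,5R)-6,6-dimethylbicyclo[3.1.1]hept-2-en-2-yl]-4,6,6-trimethylcyclohexane-1,3,5-trione (dienol tautomer) | CC1=C(O)C(C)(C)C(O)=C(C1=O)C2=CC[C@@H]3C[C@H]2C3(C)C | intermediate
13 | 4-methylpenta-1,3-diene | C=CC=C(C)C | starting material
14 | alkylidene trione: 2-[(1S,5R)-6,6-dimethylbicyclo[3.1.1]heptan-2-ylidene]-4,6,6-trimethylcyclohexane-1,3,5-trione (either alkene geometry) | CC1=C(O)C(C)(C)C(=O)C(C1=O)=C2CC[C@@H]3C[C@H]2C3(C)C | intermediate (not isolated)
15 | spiro-dihydropyran cycloadduct: 7-hydroxy-6,8,8-trimethyl-2-(2-methylprop-1-enyl)-2,3-dihydrospiro[chromene-4,2'-pinan]-5(8H)-one; ring CH2 on pinane C2 anti to the gem-dimethyl bridge; drawn as one epimer at the O-bearing CH and as the regioisomer closed through the carbonyl next to CMe2 | CC1=C(O)C(C)(C)C2=C(C1=O)[C@@]3(C[C@H](O2)C=C(C)C)CC[C@@H]4C[C@H]3C4(C)C | intermediate (not isolated)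
16 | 2-[(1S,2S,5R)-6,6-dimethyl-2-(4-methylpent-3-en-1-yl)bicyclo[3.1.1]heptan-2-yl]-4,6,6-trimethylcyclohexane-1,3,5-trione (dienol tautomer; side chain anti, ring A syn to the gem-dimethyl bridge) | CC1=C(O)C(C)(C)C(O)=C(C1=O)[C@@]2(CCC=C(C)C)CC[C@@H]3C[C@H]2C3(C)C | intermediate
17 | O-demethyl target: ring A (4-hydroxy-3,5,5-trimethylcyclohex-3-ene-2,6-dione) spiro at C1 to a cyclopentane that carries isopropyl on the adjacent carbon and is spiro-fused at the other adjacent carbon to pinane C2; pinane C1 (S), C2 (R), C5 (R); ring A spiro carbon (R); CH-isopropyl (R) | OC1=C(C)C(=O)[C@@]2(C(=O)C1(C)C)[C@@H](C(C)C)CC[C@@]21CC[C@@H]2C[C@H]1C2(C)C | intermediate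
18 | CNP0307059.1: as 17 with OMe in place of the enol OH; pinane C1 (S), C2 (R), C5 (R); ring A spiro carbon (R); CH-isopropyl (R) | COC1=C(C)C(=O)[C@@]2(C(=O)C1(C)C)[C@@H](C(C)C)CC[C@@]21CC[C@@H]2C[C@H]1C2(C)C | target

## Step count and risks

Total steps: 8. Longest linear sequence: 6 (steps 3–8 from 6; equally steps 1, 2, 5–8 from 1).

**Step 5 (condensation of a hindered ketone with a cyclic trione; Lewis acid near the cyclobutane).** Fallback: set out from 10 and make the C–C bond by cross-coupling instead of condensation. LDA then PhNTf2 converts 10 into (1S,5R)-6,6-dimethylbicyclo[3.1.1]hept-2-en-2-yl trifluoromethanesulfonate F1. Pd(OAc)2/tBuXPhos with K3PO4 in dioxane at 80 °C couples F1 with the CH2 of 5 (α-alkenylation of a cyclic 1,3-dione). This comes back to the route at 12.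

**Step 6 (cycloaddition at a fully substituted oxadiene terminus; regiochemistry of hydride delivery).** Fallback: set out from 10 and form the C2–ring A bond by a stereoretentive allylic substitution. Vinylmagnesium bromide adds to 10 anti to the gem-dimethyl bridge to give (1S,2R,5R)-2-ethenyl-6,6-dimethylbicyclo[3.1.1]heptan-2-ol F2. n-BuLi then ClCO2Me gives its methyl carbonate F3. RhCl(PPh3)3/P(OMe)3 with the sodium salt of 5 substitutes the tertiary carbonate with net retention (double inversion) to give the 2-(2-ethenylpinan-2-yl) trione F4, ring A syn to the bridge. Excess 9-BBN (enol OH groups are borylated and freed on work-up) gives the primary B-alkyl-9-BBN adduct F5. Pd(dppf)Cl2 and K3PO4 couple it with 1-bromo-2-methylprop-1-ene. This comes back to the route at 16.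

**Step 7 (the proposed new cyclisation).** Two things are uncertain: the catalytic turnover in the presence of a second, non-productive enol, and the diastereoselectivity at the spiro carbon. The two ring A arms differ only beyond the carbonyls, so a modest ratio with chromatographic separation of the spiro epimer should be expected. Fallback with known chemistry: set out from 16 and use Snider's oxidative radical cyclisation. Mn(OAc)3·2H2O and Cu(OAc)2·H2O in AcOH at 25–50 °C give the isopropenyl spiro-triketone F6. H2 over Pd/C in EtOAc then saturates the isopropenyl group. This comes back to the route at 17.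

## Further compounds

F1 | step 5 | (1S,5R)-6,6-dimethylbicyclo[3.1.1]hept-2-en-2-yl trifluoromethanesulfonate | O=S(=O)(OC1=CC[C@@H]2C[C@H]1C2(C)C)C(F)(F)F
F2 | step 6 | (1S,2R,5R)-2-ethenyl-6,6-dimethylbicyclo[3.1.1]heptan-2-ol | O[C@@]1(C=C)CC[C@@H]2C[C@H]1C2(C)C
F3 | step 6 | methyl carbonate of F2 | COC(=O)O[C@@]1(C=C)CC[C@@H]2C[C@H]1C2(C)C
F4 | step 6 | 2-(2-ethenyl-6,6-dimethylbicyclo[3.1.1]heptan-2-yl)-4,6,6-trimethylcyclohexane-1,3,5-trione (ring A syn to the gem-dimethyl bridge) | CC1=C(O)C(C)(C)C(O)=C(C1=O)[C@@]2(C=C)CC[C@@H]3C[C@H]2C3(C)C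
F5 | step 6 | B-alkyl-9-borabicyclo[3.3.1]nonane adduct of F4 (boron on the terminal carbon) | CC1=C(O)C(C)(C)C(O)=C(C1=O)[C@@]2(CCB3C4CCCC3CCC4)CC[C@@H]5C[C@H]2C5(C)C
F6 | step 7 | isopropenyl analogue of 17 (prop-1-en-2-yl in place of isopropyl) | OC1=C(C)C(=O)[C@@]2(C(=O)C1(C)C)[C@@H](C(C)=C)CC[C@@]21CC[C@@H]2C[C@H]1C2(C)C
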